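(The numbers in the tables are simulated with made-up constants, noise included.)

Two questions stand here, and the height of the peak can be reached from two readings.

all flasks: catalyst 0.44 mM

| charge | starting material | partner | second substrate | remark | time |
|---|---|---|---|---|---|
| delta | 0.070 M | 0.040 M | 0.050 M | run made earlier |  |
| beta | 0.11 M | 0.040 M | 0.050 M | run made earlier |  |
| flask | 0.050 M | 0.0400 M | 0.0500 M |  | 1.5 h |

| run | time / min | target / % |
|---|---|---|
| delta | 0.833 | 21 |
| delta | 2.00 | 27 |
| delta | 4.00 | 22 |
| delta | 10.0 | 14 |
| delta | 20.0 | 8 |
| delta | 40.0 | 1 |
| delta | 90.0 | 0 |
| beta | 0.833 | 17 |
| beta | 2.00 | 20 |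
| beta | 4.00 | 11 |
| beta | 10.0 | 5 |
| beta | 20.0 | 0 |
| beta | 40.0 | 0 |
| beta | 90.0 | 0 |

(scatter of a reading: 1.5 percentage points)

- in percentages every species weighs as the starting material in it: one side product counts as two
- steps that have been proposed: starting material + partner + catalyst -> catalyst + target; second substrate + partner + catalyst -> catalyst + second product; second substrate <-> dormant form; starting material + target -> side product; 2 second substrate -> homo dimer

* time up to 1.5 h at which target stands highest
* the amount of target, in percent of the starting material charged, at that time

Take m, the peak amount of target in M, as reading × charge c of starting material: 0.0189 M in delta, 0.0220 M in beta. Partner, second substrate and catalyst are charged alike in both runs and the flask, so you can leave them aside. Your rule is then the exponent n with which the peak amount follows the charge of starting material: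

n = ln(m_beta/m_delta) / ln(c_beta/c_delta) = 0.336

Which readings must you trust? The flask lies outside the two runs, on delta's side, so the answer goes as m_delta^(1+w) / m_beta^w, with

w = ln(c_delta/c) / ln(c_beta/c_delta) = 0.744

One scatter of 1.5 percentage points on delta's peak moves the answer by 3.3 points, and on beta's peak by 1.9 points. The later readings don't enter. Now the number:

peak = m_delta × (c/c_delta)^n / c = 33.8%

For the time, both runs read highest at 2.00 min; I place the flask later, between that and 4.00 min.

The forecast gives 0.04 h and 33%, holding that “starting material and second substrate compete about equally for partner”.

The flask peaks at 3.29 min with 34.3%, against the 33.8% from n.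

    starting material + partner + catalyst → catalyst + target (k = 610 M⁻² s⁻¹)
    second substrate + partner + catalyst → catalyst + second product (k = 1200 M⁻² s⁻¹)
    second substrate ⇌ dormant form (K = 0.690, k = 0.00760 s⁻¹)
    starting material + target → side product (k = 0.0440 M⁻¹ s⁻¹)
    2 second substrate → homo dimer (k = 0.460 M⁻¹ s⁻¹)

Of the effects tried on the height of the flask's peak, the wearing away of partner, the limiting reagent, is the largest single one: in the run without that wearing away the peak stands at 83.7% against 34.3%. For the neighbour flask with 0.020 M of starting material, n gives 62.0%, and that flask reaches 65.5%.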